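**Retrosynthetic overview**
1. Target 23 comes from benzyl ester 22 by hydrogenolysis of three benzyl groups. 22 comes from diol ester 21 (acetylation), which comes from hydroxy carboxylate 20 (benzylation), keto carboxylate 19 (enzymatic reduction, sets C2') and isocoumarin 18 (KOH opening).
2. Isocoumarin 18 is cut in one step into silylaryl triflate 8 (as its aryne), alkyne 14 and CO2 15; this forms C2–C1', C1–C7 and O–C2'.
3. The strategy rests on this feature: ring carbons C1 and C2 carry the carboxyl carbon C7 and the chain carbon C1' side by side, the C6 oxygen flanks C1 (C4 oxygen para to C1), and the C2' oxygen can reach C7 to close a six-membered lactone, so the target is an opened and reduced 3-alkyl-6,8-dioxygenated isocoumarin.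
4. 8 comes from 3,5-bis(benzyloxy)phenol 1 by carbamate-directed ortho-silylation and triflation. 14 comes from dec-1-yne 9 and (S)-propylene oxide 10 (source of C12'), then alkyne zipper and acetylation.
5. Ring order: the benzene ring is bought; the lactone ring is the only ring formed (step 7) and is opened again in step 8.

Key step: step 7

Remark: 1 is taken as a purchasable phenol; atom labels follow the target (ring C1 bears C7, C2 bears C1', oxygens on C4 and C6, chain C1'–C13' with acetoxy groups on C2' (R) and C12' (S)).

**Step 1**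
Reactants: 1 3,5-bis(benzyloxy)phenol
Product: 2 3,5-bis(benzyloxy)phenyl N-isopropylcarbamate
Conditions: i-PrNCO, Et3N (cat.), CH2Cl2, rt
Reagents that add atoms: isopropyl isocyanate, CC(C)N=C=O
Why: Base-catalysed addition of the phenol O–H across the isocyanate (carbamoylation) should be clean, and the benzyl ethers are inert to it.

**Step 2**
Reactants: 2 3,5-bis(benzyloxy)phenyl N-isopropylcarbamate
Product: 6 3,5-bis(benzyloxy)-2-(trimethylsilyl)phenyl N-isopropylcarbamate, via N-silyl carbamate 3 (not isolated), via ortho-lithiated carbamate 4 (not isolated), via N-silyl C-silyl carbamate 5 (not isolated)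
Conditions: TBSOTf, TMEDA, Et2O, 0 °C → rt; n-BuLi, TMEDA, −78 °C; TMSCl, −78 °C → rt; aq. NaHSO4
Reagents that add atoms: chlorotrimethylsilane, C[Si](C)(C)Cl
Why: Directed ortho-metalation of an O-aryl carbamate, in which in-situ N-silylation removes the acidic N–H and slows the anionic ortho-Fries shift, n-BuLi/TMEDA should lithiate C2 between the carbamate and a benzyloxy oxygen (both ortho sites are equivalent by symmetry and this doubly coordinated site should be metalated at −78 °C faster than the benzylic CH2 groups), TMSCl traps the aryllithium and the acidic work-up strips the N-silyl group.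

**Step 3**
Reactants: 6 3,5-bis(benzyloxy)-2-(trimethylsilyl)phenyl N-isopropylcarbamate
Product: 8 3,5-bis(benzyloxy)-2-(trimethylsilyl)phenyl trifluoromethanesulfonate (fragment 1), via silylphenol 7 (not isolated)
Conditions: DBU, Et2NH, MeCN, 40 °C; then PhNTf2, rt
Reagents that add atoms: N-phenylbis(trifluoromethanesulfonimide), O=S(=O)(N(c1ccccc1)S(=O)(=O)C(F)(F)F)C(F)(F)F
Why: The secondary carbamate is cleaved by E1cB elimination (the isocyanate is scavenged by Et2NH as a urea) and the phenoxide left behind is O-sulfonylated by PhNTf2, a mild triflating agent that should leave the aryl–silicon bond and the benzyl ethers intact.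

**Step 4**
Reactants: 9 dec-1-yne, 10 (S)-propylene oxide
Product: 12 (S)-tridec-4-yn-2-ol, via lithium decynide 11 (not isolated)
Conditions: n-BuLi, THF, −78 °C; BF3·OEt2; then 10, −78 °C; aq. NH4Cl
Reagents that add atoms: none
Why: Epoxide opening by a lithium acetylide under BF3 activation (Yamaguchi–Hirao alkynylation) occurs by SN2 attack at the unsubstituted CH2, so the C–O stereocentre of 10 is not touched and becomes (S)-C2 of 12, the later C12'.

**Step 5**
Reactants: 12 (S)-tridec-4-yn-2-ol
Product: 13 (S)-tridec-12-yn-2-ol
Conditions: KH, H2N(CH2)3NH2, 0 °C → rt; then H2O, 0 °C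
Reagents that add atoms: none
Why: Acetylene zipper reaction, in which potassium 3-aminopropylamide moves the triple bond along the chain by repeated propargyl–allenyl proton shifts until the terminal acetylide (the thermodynamic sink) is reached, while the C2 alkoxide blocks migration towards the carbinol carbon, so the (S) centre should be kept.

**Step 6**
Reactants: 13 (S)-tridec-12-yn-2-ol
Product: 14 (S)-tridec-12-yn-2-yl acetate (fragment 2)
Conditions: Ac2O, pyridine, DMAP (cat.), CH2Cl2, 0 °C → rt
Reagents that add atoms: acetic anhydride, CC(=O)OC(C)=O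
Why: DMAP-catalysed acylation breaks no bond at the stereocentre (retention), and the acetate masks a hydroxyl that would otherwise add to the aryne in step 7 and is later removed by the KOH of step 8 without an extra step.

**Step 7**
Reactants: 8 fragment 1 (1.5 equiv), 14 fragment 2 (limiting), 15 carbon dioxide
Product: 18 3-[(10S)-10-acetoxyundecyl]-6,8-bis(benzyloxy)-1H-isochromen-1-one, via benzyne 16 (not isolated), via alkynylbenzoate salt 17 (not isolated)
Conditions: IPrCuCl (10 mol%; IPr = 1,3-bis(2,6-diisopropylphenyl)imidazol-2-ylidene), CsF, Cs2CO3, CO2 (1 atm), MeCN, 60 °C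
Reagents that add atoms: none
Why: CsF removes the silyl group of 8 and triflate leaves, releasing aryne 16 at low concentration, while Cs2CO3 and IPrCuCl turn 14 into the carbene-bound acetylide of monovalent copper. The acetylide adds across the strained triple bond (alkynylcupration, C2–C1'), the aryl–copper bond inserts CO2 (C1–C7) to give carboxylate 17, the carboxylate oxygen attacks the copper-activated alkyne (O–C2'), and protonolysis of the vinyl–copper bond at C1' by 14 or bicarbonate returns the acetylide. The closest known reaction is the IPrCuCl-catalysed three-component coupling of silylaryl triflates, terminal alkynes and CO2 to 3-substituted isocoumarins, applied here to a 3,5-dialkoxybenzyne. The one ring closes 6-endo-dig at the alkyne carbon that carries the chain, which the bulky carbene ligand should favour over 5-exo-dig closure to an alkylidenephthalide; no stereocentre is formed and C12' is remote. The step needs the acetylide to bond to the aryne carbon remote from the flanking benzyloxy group so that copper, and then C7, sits at C1 next to the C6 oxygen; the inductive pull of that C–O bond distorts the aryne, makes the remote carbon the electrophilic one and stabilises the aryl–metal bond at C1, as 3-alkoxybenzynes generally show. The benzyl ethers and the secondary acetate should be inert to CsF, Cs2CO3 and CO2 in dry MeCN.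

**Step 8**
Reactants: 18 3-[(10S)-10-acetoxyundecyl]-6,8-bis(benzyloxy)-1H-isochromen-1-one
Product: 19 potassium 2,4-bis(benzyloxy)-6-[(12S)-12-hydroxy-2-oxotridecyl]benzoate
Conditions: KOH, THF/H2O, 60 °C; then KH2PO4 to pH 7.5, THF evaporated (solution used directly)
Reagents that add atoms: potassium hydroxide, [K+].[OH-]
Why: Saponification, in which hydroxide adds to the lactone carbonyl C7, the enolate leaving group tautomerises to the C2' ketone and the C12' acetate is hydrolysed in the same pot, while leaving out alcohol cosolvents avoids alcoholysis to a hindered ester and keeping the pH at or above 7 prevents the keto acid from dehydrating back to 18.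

**Step 9**
Reactants: 19 potassium 2,4-bis(benzyloxy)-6-[(12S)-12-hydroxy-2-oxotridecyl]benzoate
Product: 20 potassium 2,4-bis(benzyloxy)-6-[(2R,12S)-2,12-dihydroxytridecyl]benzoate
Conditions: (R)-selective ketoreductase (chosen from a screening panel), NADP+ (cat.), i-PrOH (15% v/v), phosphate buffer pH 7.5, 30 °C; salt recovered by lyophilisation, never acidified
Reagents that add atoms: none
Why: Biocatalytic asymmetric ketone reduction, in which the NADPH-loaded enzyme delivers hydride to one face of the C2' carbonyl, its pocket telling the arylmethyl flank from the long alkyl flank (a bulky–bulky ketone of the kind engineered ketoreductases accept) and so setting C2' as (R), with i-PrOH recycling the cofactor, the carboxylate form keeping the substrate in water and unable to lactonise, and C12' remote and unaffected.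

**Step 10**
Reactants: 20 potassium 2,4-bis(benzyloxy)-6-[(2R,12S)-2,12-dihydroxytridecyl]benzoate
Product: 21 benzyl 2,4-bis(benzyloxy)-6-[(2R,12S)-2,12-dihydroxytridecyl]benzoate
Conditions: BnBr, KHCO3, DMF, rt; neutral work-up, crude product used at once
Reagents that add atoms: benzyl bromide, BrCc1ccccc1
Why: SN2 O-alkylation of the carboxylate by benzyl bromide leaves the two secondary alcohols free because bicarbonate does not deprotonate them, and the benzyl ester, shielded by two ortho substituents, should close onto the C2' hydroxyl only slowly under these near-neutral conditions.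

**Step 11**
Reactants: 21 benzyl 2,4-bis(benzyloxy)-6-[(2R,12S)-2,12-dihydroxytridecyl]benzoate
Product: 22 benzyl 2,4-bis(benzyloxy)-6-[(2R,12S)-2,12-diacetoxytridecyl]benzoate
Conditions: Ac2O, pyridine, DMAP (cat.), CH2Cl2, 0 °C
Reagents that add atoms: acetic anhydride, CC(=O)OC(C)=O
Why: DMAP-catalysed acylation of both secondary alcohols should be faster than ring closure onto the hindered ester and breaks no C–O bond at C2' or C12', so both configurations are retained.

**Step 12**
Reactants: 22 benzyl 2,4-bis(benzyloxy)-6-[(2R,12S)-2,12-diacetoxytridecyl]benzoate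
Product: 23 2-[(2R,12S)-2,12-diacetoxytridecyl]-4,6-dihydroxybenzoic acid
Conditions: H2 (1 atm), Pd/C, EtOAc, rt
Reagents that add atoms: none
Why: Heterogeneous hydrogenolysis of the three benzylic C–O bonds (two aryl benzyl ethers and the benzyl ester) over palladium on carbon at room temperature under neutral conditions should leave the acetates, the homobenzylic C2'–O bond and the arene untouched, and avoiding heat or acid spares the salicylic-type acid from decarboxylation.

**Compound list**
1 | 3,5-bis(benzyloxy)phenol | Oc1cc(OCc2ccccc2)cc(OCc2ccccc2)c1 | starting material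
2 | 3,5-bis(benzyloxy)phenyl N-isopropylcarbamate | CC(C)NC(=O)Oc1cc(OCc2ccccc2)cc(OCc2ccccc2)c1 | intermediate
3 | 3,5-bis(benzyloxy)phenyl N-(tert-butyldimethylsilyl)-N-isopropylcarbamate | CC(C)N(C(=O)Oc1cc(OCc2ccccc2)cc(OCc2ccccc2)c1)[Si](C)(C)C(C)(C)C | intermediate
4 | 2-lithio-3,5-bis(benzyloxy)phenyl N-(tert-butyldimethylsilyl)-N-isopropylcarbamate | [Li]c1c(OC(=O)N(C(C)C)[Si](C)(C)C(C)(C)C)cc(OCc2ccccc2)cc1OCc1ccccc1 | intermediate
5 | 3,5-bis(benzyloxy)-2-(trimethylsilyl)phenyl N-(tert-butyldimethylsilyl)-N-isopropylcarbamate | C[Si](C)(C)c1c(OC(=O)N(C(C)C)[Si](C)(C)C(C)(C)C)cc(OCc2ccccc2)cc1OCc1ccccc1 | intermediate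
6 | 3,5-bis(benzyloxy)-2-(trimethylsilyl)phenyl N-isopropylcarbamate | C[Si](C)(C)c1c(OC(=O)NC(C)C)cc(OCc2ccccc2)cc1OCc1ccccc1 | intermediate
7 | 3,5-bis(benzyloxy)-2-(trimethylsilyl)phenol | C[Si](C)(C)c1c(O)cc(OCc2ccccc2)cc1OCc1ccccc1 | intermediate
8 | 3,5-bis(benzyloxy)-2-(trimethylsilyl)phenyl trifluoromethanesulfonate (fragment 1) | C[Si](C)(C)c1c(OS(=O)(=O)C(F)(F)F)cc(OCc2ccccc2)cc1OCc1ccccc1 | intermediate
9 | dec-1-yne | C#CCCCCCCCC | starting material
10 | (S)-propylene oxide, (2S)-2-methyloxirane | C[C@H]1CO1 | starting material
11 | lithium dec-1-yn-1-ide | [Li]C#CCCCCCCCC | intermediate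
12 | (S)-tridec-4-yn-2-ol | C[C@H](O)CC#CCCCCCCCC | intermediate
13 | (S)-tridec-12-yn-2-ol | C[C@H](O)CCCCCCCCCC#C | intermediate
14 | (S)-tridec-12-yn-2-yl acetate (fragment 2) | C#CCCCCCCCCC[C@H](C)OC(C)=O | intermediate
15 | carbon dioxide | O=C=O | starting material
16 | 3,5-bis(benzyloxy)benzyne (1,2-didehydro-3,5-bis(benzyloxy)benzene) | C1#CC(OCc2ccccc2)=CC(OCc2ccccc2)=C1 | intermediate
17 | caesium 2-[(12S)-12-acetoxytridec-1-yn-1-yl]-4,6-bis(benzyloxy)benzoate (in exchange with its IPrCu carboxylate) | [Cs+].[O-]C(=O)c1c(C#CCCCCCCCCC[C@H](C)OC(C)=O)cc(OCc2ccccc2)cc1OCc1ccccc1 | intermediate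
18 | 3-[(10S)-10-acetoxyundecyl]-6,8-bis(benzyloxy)-1H-isochromen-1-one | CC(=O)O[C@@H](C)CCCCCCCCCC1=Cc2cc(OCc3ccccc3)cc(OCc3ccccc3)c2C(=O)O1 | intermediate
19 | potassium 2,4-bis(benzyloxy)-6-[(12S)-12-hydroxy-2-oxotridecyl]benzoate | [K+].[O-]C(=O)c1c(CC(=O)CCCCCCCCC[C@H](C)O)cc(OCc2ccccc2)cc1OCc1ccccc1 | intermediate
20 | potassium 2,4-bis(benzyloxy)-6-[(2R,12S)-2,12-dihydroxytridecyl]benzoate | [K+].[O-]C(=O)c1c(C[C@H](O)CCCCCCCCC[C@H](C)O)cc(OCc2ccccc2)cc1OCc1ccccc1 | intermediate
21 | benzyl 2,4-bis(benzyloxy)-6-[(2R,12S)-2,12-dihydroxytridecyl]benzoate | O=C(OCc1ccccc1)c1c(C[C@H](O)CCCCCCCCC[C@H](C)O)cc(OCc2ccccc2)cc1OCc1ccccc1 | intermediate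
22 | benzyl 2,4-bis(benzyloxy)-6-[(2R,12S)-2,12-diacetoxytridecyl]benzoate | O=C(OCc1ccccc1)c1c(C[C@H](OC(C)=O)CCCCCCCCC[C@H](C)OC(C)=O)cc(OCc2ccccc2)cc1OCc1ccccc1 | intermediate
23 | 2-[(2R,12S)-2,12-diacetoxytridecyl]-4,6-dihydroxybenzoic acid | CC(=O)O[C@H](CCCCCCCCC[C@H](C)OC(C)=O)Cc1cc(O)cc(O)c1C(=O)O | target

**Step count and risks**
Total: 12 steps. Longest linear sequence: 9 steps (steps 1–3 or 4–6, then 7–12).

Steps most likely to fail:

Step 7. The aryl–copper bond, flanked by a benzyloxy group and the alkynyl group, may be protonated before it takes up CO2; the carboxylate may close 5-exo-dig to the alkylidenephthalide; or the acetylide may add at the wrong aryne carbon. The fallback makes the C2–C1' bond by Sonogashira coupling on a benzoate that already carries C7 and closes the lactone separately; it sets out from 14 and returns at 18. Purchased methyl 2,4,6-trihydroxybenzoate F1 is benzylated twice (BnBr, K2CO3, acetone; the hydroxyl hydrogen-bonded to the ester carbonyl should remain) to methyl 2,4-bis(benzyloxy)-6-hydroxybenzoate F2. Tf2O/pyridine converts this to methyl 2,4-bis(benzyloxy)-6-(trifluoromethylsulfonyloxy)benzoate F3. Coupling with 14 (PdCl2(PPh3)2, CuI, Et3N, DMF, 70 °C) should give methyl 2-[(12S)-12-acetoxytridec-1-yn-1-yl]-4,6-bis(benzyloxy)benzoate F4. Ph3PAuCl/AgOTf (cat.) in wet CH2Cl2 should then close the ester carbonyl oxygen 6-endo-dig onto the alkyne with loss of methanol, giving 18.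

Step 9. The enzyme panel may not accept the large amphiphilic keto carboxylate, or may reduce it with poor facial selectivity. The fallback sets C2' by hydrogenation of the enol-ester double bond instead; it sets out from 18 and returns at 20. Enantioselective hydrogenation of isocoumarins to 3-substituted dihydroisocoumarins is a known reaction class. Here it would use H2 under pressure with a chiral ruthenium catalyst made from Ru(cod)(2-methylallyl)2, a chiral N-heterocyclic carbene (from an imidazolinium tetrafluoroborate bearing 1-(1-naphthyl)ethyl groups and KOt-Bu) and a chiral 1,2-diphenylethane-1,2-diamine, with the ligand enantiomers picked for the (3R) product. This should give (3R)-3-[(10S)-10-acetoxyundecyl]-6,8-bis(benzyloxy)-3,4-dihydro-1H-isochromen-1-one F5. KOH in THF/H2O then opens the lactone and removes the acetate to give 20.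

Step 10. The free C2' hydroxyl may close onto the new benzyl ester with loss of benzyl alcohol during benzylation or handling. The fallback makes no ester; it sets out from 20 and returns at 23. Salt 20 is acetylated directly (Ac2O in excess, pyridine, DMAP, 0 °C). The mixed anhydride that forms at the doubly ortho-substituted carboxyl group should pass on its acetyl group and not its aroyl group (the selectivity on which Yamaguchi-type mixed anhydrides depend), and is hydrolysed on aqueous work-up to 2,4-bis(benzyloxy)-6-[(2R,12S)-2,12-diacetoxytridecyl]benzoic acid F6. Hydrogenolysis (H2, Pd/C, EtOAc) then gives 23. Material that lactonises would be F5 and can be returned to 20 with aqueous KOH.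

**Further compounds**
F1 | step 7 | methyl 2,4,6-trihydroxybenzoate (purchased) | COC(=O)c1c(O)cc(O)cc1O
F2 | step 7 | methyl 2,4-bis(benzyloxy)-6-hydroxybenzoate | COC(=O)c1c(O)cc(OCc2ccccc2)cc1OCc1ccccc1
F3 | step 7 | methyl 2,4-bis(benzyloxy)-6-(trifluoromethylsulfonyloxy)benzoate | COC(=O)c1c(OS(=O)(=O)C(F)(F)F)cc(OCc2ccccc2)cc1OCc1ccccc1
F4 | step 7 | methyl 2-[(12S)-12-acetoxytridec-1-yn-1-yl]-4,6-bis(benzyloxy)benzoate | COC(=O)c1c(C#CCCCCCCCCC[C@H](C)OC(C)=O)cc(OCc2ccccc2)cc1OCc1ccccc1
F5 | step 9 | (3R)-3-[(10S)-10-acetoxyundecyl]-6,8-bis(benzyloxy)-3,4-dihydro-1H-isochromen-1-one | CC(=O)O[C@@H](C)CCCCCCCCC[C@@H]1Cc2cc(OCc3ccccc3)cc(OCc3ccccc3)c2C(=O)O1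
F6 | step 10 | 2,4-bis(benzyloxy)-6-[(2R,12S)-2,12-diacetoxytridecyl]benzoic acid | O=C(O)c1c(C[C@H](OC(C)=O)CCCCCCCCC[C@H](C)OC(C)=O)cc(OCc2ccccc2)cc1OCc1ccccc1
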